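**Plan**

- Retrosynthesis: the silyl ether on the C7 oxygen is cut first, then the C4–C4a acyl–aryl bond of ring C, then the O1–C2 aryl ether bond. This separates a ring A bromophenol from a ring B cinnamyl carbonate, in which the C8–prenyl bond and the pyran ring of the chromene are cut last.
- Forward: the chromene ring of ring B closes first (propargyl ether Claisen cascade), prenyl is coupled on, and the aldehyde is extended to an (E)-cinnamyl carbonate. Ring A is then joined through O1 to C2, the vinyl group is raised to the C4 N-methoxy-N-methylamide, ring C closes, and desilylation ends the route.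
- Stereochemistry: the only stereocentre, C2 (R), is set by ligand-controlled iridium-catalysed allylic etherification. It is never exposed to acid afterwards, because its C2–O1 bond is an ionisable para-alkoxybenzylic ether.
- Enabling feature: C4a is the ring A carbon ortho to O1, and the O1–C2–C3 tether puts the C4 carbonyl five atoms from it. A bromine on C4a (para to the C7 oxygen, bought in with 4-bromoresorcinol) is exchanged for lithium, and the aryllithium closes the six-membered ring C on the amide at −78 °C.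
- This base-only, cryogenic closure spares the prenyl group, the chromene and the C2 ether, which a Friedel–Crafts acylation would not.

Key step: step 12

Assumption: the (Ra,Rc,Rc) phosphoramidite is taken to give the (R)-ether, as is usual for heteroatom nucleophiles and aryl-substituted allyl carbonates with this catalyst type; if the opposite sense is found, the enantiomeric ligand is used and nothing else changes.

**Route**

Step 1
Reactants: 1 3-bromo-4-hydroxybenzaldehyde; 2 3-chloro-3-methylbut-1-yne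
Product: 3 3-bromo-4-[(2-methylbut-3-yn-2-yl)oxy]benzaldehyde
Conditions: DBU, CuCl2·2H2O (cat.), MeCN, 0 °C → rt
Reagents that add atoms: none
Why: Copper-catalysed O-propargylation of the phenoxide with the tertiary propargylic chloride is the standard entry to aryl 1,1-dimethylpropargyl ethers and should tolerate the ortho-bromine and the aldehyde.

Step 2
Reactants: 3 3-bromo-4-[(2-methylbut-3-yn-2-yl)oxy]benzaldehyde
Product: 5 8-bromo-2,2-dimethyl-2H-chromene-6-carbaldehyde, via allenylphenol 4 (not isolated)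
Conditions: PhNEt2, 190 °C
Reagents that add atoms: none
Why: Aromatic propargyl Claisen rearrangement to the only free ortho position, tautomerisation to allenylphenol 4, 1,5-hydrogen shift and 6π-oxa-electrocyclisation should give the 2,2-dimethylchromene.

Step 3
Reactants: 5 8-bromo-2,2-dimethyl-2H-chromene-6-carbaldehyde; 6 tributyl(3-methylbut-2-en-1-yl)stannane
Product: 7 2,2-dimethyl-8-(3-methylbut-2-en-1-yl)-2H-chromene-6-carbaldehyde
Conditions: Pd(PPh3)4 (5 mol %), DMF, 90 °C
Reagents that add atoms: none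
Why: Migita–Kosugi–Stille coupling of the aryl bromide (activated by the para-formyl group) with the prenylstannane is expected to give the linear prenyl arene, the aldehyde and chromene alkene being inert to zerovalent palladium here.

Step 4
Reactants: 7 2,2-dimethyl-8-(3-methylbut-2-en-1-yl)-2H-chromene-6-carbaldehyde; 8 triethyl phosphonoacetate
Product: 9 ethyl (E)-3-[2,2-dimethyl-8-(3-methylbut-2-en-1-yl)-2H-chromen-6-yl]prop-2-enoate
Conditions: NaH, THF, 0 °C → rt
Reagents that add atoms: none
Why: Horner–Wadsworth–Emmons olefination with the stabilised phosphonate anion should give the (E)-cinnamate.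

Step 5
Reactants: 9 ethyl (E)-3-[2,2-dimethyl-8-(3-methylbut-2-en-1-yl)-2H-chromen-6-yl]prop-2-enoate
Product: 10 (E)-3-[2,2-dimethyl-8-(3-methylbut-2-en-1-yl)-2H-chromen-6-yl]prop-2-en-1-ol
Conditions: i-Bu2AlH (2.2 equiv), CH2Cl2, −78 °C; aq KNaC4H4O6 work-up
Reagents that add atoms: none
Why: 1,2-Reduction of the conjugated ester by the aluminium hydride at low temperature should give the (E)-allylic alcohol without touching the alkenes.

Step 6
Reactants: 10 (E)-3-[2,2-dimethyl-8-(3-methylbut-2-en-1-yl)-2H-chromen-6-yl]prop-2-en-1-ol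
Product: 11 (E)-3-[2,2-dimethyl-8-(3-methylbut-2-en-1-yl)-2H-chromen-6-yl]prop-2-en-1-yl methyl carbonate
Conditions: ClCO2Me, pyridine, CH2Cl2, 0 °C; chromatography on Et3N-deactivated silica
Reagents that add atoms: methyl chloroformate, COC(=O)Cl
Why: O-Acylation of the primary allylic alcohol installs the carbonate leaving group needed for ionisation to the allyl–iridium complex.

Step 7
Reactants: 12 4-bromobenzene-1,3-diol (4-bromoresorcinol)
Product: 13 2-bromo-5-[(triisopropylsilyl)oxy]phenol
Conditions: TIPSCl (1.0 equiv), imidazole, DMF, 0 °C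
Reagents that add atoms: triisopropylsilyl chloride, CC(C)[Si](Cl)(C(C)C)C(C)C
Why: Silyl ether formation with the bulky chloride is expected at the hydroxyl para to bromine, because the hydroxyl flanked by bromine is hindered and less nucleophilic; the TIPS ether should survive methoxide, perborate and t-BuLi.

Step 8
Reactants: 13 2-bromo-5-[(triisopropylsilyl)oxy]phenol; 11 (E)-3-[2,2-dimethyl-8-(3-methylbut-2-en-1-yl)-2H-chromen-6-yl]prop-2-en-1-yl methyl carbonate
Product: 15 {4-bromo-3-[(1R)-1-[2,2-dimethyl-8-(3-methylbut-2-en-1-yl)-2H-chromen-6-yl]prop-2-en-1-yloxy]phenoxy}triisopropylsilane, via lithium phenoxide 14 (not isolated)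
Conditions: 13 (2 equiv), LiN(SiMe3)2 (2 equiv), THF, 0 °C; then 11, [Ir(cod)Cl]2 (2 mol %), (Ra,Rc,Rc)-O,O'-(1,1'-binaphthyl-2,2'-diyl) N,N-bis(1-phenylethyl)phosphoramidite (4 mol %, pre-activated with n-PrNH2), THF, rt
Reagents that add atoms: lithium bis(trimethylsilyl)amide, [Li]N([Si](C)(C)C)[Si](C)(C)C (supplies only the lithium of intermediate 14)
Why: In this iridium-catalysed asymmetric allylic etherification the cyclometalated iridium–phosphoramidite ionises the carbonate and the aryloxide attacks the aryl-substituted allyl terminus anti to the metal, so the branched ether forms and the ligand configuration sets C2 as (R).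

Step 9
Reactants: 15 {4-bromo-3-[(1R)-1-[2,2-dimethyl-8-(3-methylbut-2-en-1-yl)-2H-chromen-6-yl]prop-2-en-1-yloxy]phenoxy}triisopropylsilane
Product: 17 (3R)-3-[2-bromo-5-(triisopropylsilyloxy)phenoxy]-3-[2,2-dimethyl-8-(3-methylbut-2-en-1-yl)-2H-chromen-6-yl]propan-1-ol, via alkylborane 16 (not isolated)
Conditions: 9-BBN (1.3 equiv), THF, 0 °C → rt; then NaBO3·4H2O, H2O, rt
Reagents that add atoms: 9-borabicyclo[3.3.1]nonane, B1C2CCCC1CCC2 (boron unit of intermediate 16 only); sodium perborate tetrahydrate (NaBO3·4H2O), [Na+].[O-]B1OO1.O.O.O.O (hydroxyl oxygen of 17)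
Why: Anti-Markovnikov hydroboration with 9-BBN should select the monosubstituted alkene over the trisubstituted prenyl and the hindered chromene alkenes, and the mild perborate oxidation leaves the aryl silyl ether intact.

Step 10
Reactants: 17 (3R)-3-[2-bromo-5-(triisopropylsilyloxy)phenoxy]-3-[2,2-dimethyl-8-(3-methylbut-2-en-1-yl)-2H-chromen-6-yl]propan-1-ol
Product: 19 (3R)-3-[2-bromo-5-(triisopropylsilyloxy)phenoxy]-3-[2,2-dimethyl-8-(3-methylbut-2-en-1-yl)-2H-chromen-6-yl]propanoic acid, via aldehyde 18 (not isolated)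
Conditions: TEMPO (0.2 equiv), PhI(OAc)2 (2.2 equiv), MeCN/H2O 1:1, rt
Reagents that add atoms: water, O
Why: Oxoammonium-catalysed (TEMPO) oxidation takes the primary alcohol through aldehyde 18 and its hydrate to the acid under near-neutral conditions that spare trisubstituted alkenes and avoid base-induced β-elimination of the aryloxide.

Step 11
Reactants: 19 (3R)-3-[2-bromo-5-(triisopropylsilyloxy)phenoxy]-3-[2,2-dimethyl-8-(3-methylbut-2-en-1-yl)-2H-chromen-6-yl]propanoic acid
Product: 21 (3R)-3-[2-bromo-5-(triisopropylsilyloxy)phenoxy]-3-[2,2-dimethyl-8-(3-methylbut-2-en-1-yl)-2H-chromen-6-yl]-N-methoxy-N-methylpropanamide, via acyl imidazolide 20 (not isolated)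
Conditions: CDI (1.2 equiv), CH2Cl2, rt; then MeNHOMe·HCl (1.5 equiv), rt
Reagents that add atoms: 1,1'-carbonyldiimidazole, O=C(n1ccnc1)n1ccnc1 (imidazolyl group of intermediate 20 only); N,O-dimethylhydroxylamine hydrochloride, CNOC.Cl
Why: Amide coupling through the acyl imidazolide needs no strong base, so the β-aryloxy stereocentre is not put at risk.

Step 12
Reactants: 21 (3R)-3-[2-bromo-5-(triisopropylsilyloxy)phenoxy]-3-[2,2-dimethyl-8-(3-methylbut-2-en-1-yl)-2H-chromen-6-yl]-N-methoxy-N-methylpropanamide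
Product: 24 (2R)-2-[2,2-dimethyl-8-(3-methylbut-2-en-1-yl)-2H-chromen-6-yl]-7-[(triisopropylsilyl)oxy]chroman-4-one, via aryllithium 22 (not isolated), via tetrahedral adduct 23 (not isolated)
Conditions: t-BuLi (2.1 equiv), THF, −78 °C, 20 min; then sat. aq NH4Cl, −78 °C → rt
Reagents that add atoms: tert-butyllithium, [Li]C(C)(C)C (supplies only the lithium of intermediates 22 and 23)
Why: Two equivalents of t-BuLi effect bromine–lithium exchange at C4a (the second destroys t-BuBr), and aryllithium 22 adds at once to the chelating N-methoxy-N-methylamide carbonyl five atoms away to give the lithium-chelated tetrahedral adduct 23, which cannot collapse or over-add until the cold NH4Cl quench releases ketone 24. The closest known reaction type is the Parham cyclization (cycliacylation) of ortho-bromoaryl ethers carrying N-methoxy-N-methylamides, which gives chroman-4-ones. Ring C closes in the 6-exo-trig mode by attack of C4a on the C4 carbonyl carbon. No stereocentre is created in the isolated product (C4 of 23 is transient), and C2 is untouched because neither its C–O nor its C–H bond takes part. The step needs regioselectivity for C4a over C6 and C8, fixed by the position of the bromine, and chemoselectivity over deprotonation at C3, which would expel the aryloxide by retro-oxa-Michael elimination; the speed of the halogen–metal exchange and of the intramolecular acyl transfer at −78 °C should secure this. Because no acid is used, the prenyl group, the chromene and the ionisable para-alkoxybenzylic C2–O1 ether should survive.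

Step 13
Reactants: 24 (2R)-2-[2,2-dimethyl-8-(3-methylbut-2-en-1-yl)-2H-chromen-6-yl]-7-[(triisopropylsilyl)oxy]chroman-4-one
Product: 25 ent-abyssinone III, (2R)-7-hydroxy-2-[2,2-dimethyl-8-(3-methylbut-2-en-1-yl)-2H-chromen-6-yl]chroman-4-one
Conditions: Bu4NF, AcOH (1:1), THF, 0 °C
Reagents that add atoms: none
Why: Fluoride cleaves the aryl O–Si bond, and the acetic acid buffer keeps the liberated phenol protonated, which should prevent base-induced ring opening (retro-oxa-Michael) and racemisation at C2.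

**Compound list**

1 | 3-bromo-4-hydroxybenzaldehyde | O=Cc1ccc(O)c(Br)c1 | starting material
2 | 3-chloro-3-methylbut-1-yne | C#CC(C)(C)Cl | starting material
3 | 3-bromo-4-[(2-methylbut-3-yn-2-yl)oxy]benzaldehyde | O=Cc1ccc(OC(C)(C)C#C)c(Br)c1 | intermediate
4 | 3-bromo-4-hydroxy-5-(3-methylbuta-1,2-dien-1-yl)benzaldehyde (allenylphenol) | O=Cc1cc(Br)c(O)c(C=C=C(C)C)c1 | intermediate
5 | 8-bromo-2,2-dimethyl-2H-chromene-6-carbaldehyde | O=Cc1cc(Br)c2OC(C)(C)C=Cc2c1 | intermediate
6 | tributyl(3-methylbut-2-en-1-yl)stannane | CCCC[Sn](CCCC)(CCCC)CC=C(C)C | starting material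
7 | 2,2-dimethyl-8-(3-methylbut-2-en-1-yl)-2H-chromene-6-carbaldehyde | O=Cc1cc(CC=C(C)C)c2OC(C)(C)C=Cc2c1 | intermediate
8 | triethyl phosphonoacetate | CCOC(=O)CP(=O)(OCC)OCC | starting material
9 | ethyl (E)-3-[2,2-dimethyl-8-(3-methylbut-2-en-1-yl)-2H-chromen-6-yl]prop-2-enoate | CCOC(=O)/C=C/c1cc(CC=C(C)C)c2OC(C)(C)C=Cc2c1 | intermediate
10 | (E)-3-[2,2-dimethyl-8-(3-methylbut-2-en-1-yl)-2H-chromen-6-yl]prop-2-en-1-ol | OC/C=C/c1cc(CC=C(C)C)c2OC(C)(C)C=Cc2c1 | intermediate
11 | (E)-3-[2,2-dimethyl-8-(3-methylbut-2-en-1-yl)-2H-chromen-6-yl]prop-2-en-1-yl methyl carbonate | COC(=O)OC/C=C/c1cc(CC=C(C)C)c2OC(C)(C)C=Cc2c1 | intermediate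
12 | 4-bromobenzene-1,3-diol (4-bromoresorcinol) | Oc1ccc(Br)c(O)c1 | starting material
13 | 2-bromo-5-[(triisopropylsilyl)oxy]phenol | Oc1cc(O[Si](C(C)C)(C(C)C)C(C)C)ccc1Br | intermediate
14 | lithium 2-bromo-5-[(triisopropylsilyl)oxy]phenoxide | [Li+].[O-]c1cc(O[Si](C(C)C)(C(C)C)C(C)C)ccc1Br | intermediate
15 | {4-bromo-3-[(1R)-1-[2,2-dimethyl-8-(3-methylbut-2-en-1-yl)-2H-chromen-6-yl]prop-2-en-1-yloxy]phenoxy}triisopropylsilane | CC(C)=CCc1cc([C@H](Oc2cc(O[Si](C(C)C)(C(C)C)C(C)C)ccc2Br)C=C)cc2c1OC(C)(C)C=C2 | intermediate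
16 | 9-{(3R)-3-[2-bromo-5-(triisopropylsilyloxy)phenoxy]-3-[2,2-dimethyl-8-(3-methylbut-2-en-1-yl)-2H-chromen-6-yl]propyl}-9-borabicyclo[3.3.1]nonane | CC(C)=CCc1cc([C@H](Oc2cc(O[Si](C(C)C)(C(C)C)C(C)C)ccc2Br)CCB2C3CCCC2CCC3)cc2c1OC(C)(C)C=C2 | intermediate
17 | (3R)-3-[2-bromo-5-(triisopropylsilyloxy)phenoxy]-3-[2,2-dimethyl-8-(3-methylbut-2-en-1-yl)-2H-chromen-6-yl]propan-1-ol | CC(C)=CCc1cc([C@H](Oc2cc(O[Si](C(C)C)(C(C)C)C(C)C)ccc2Br)CCO)cc2c1OC(C)(C)C=C2 | intermediate
18 | (3R)-3-[2-bromo-5-(triisopropylsilyloxy)phenoxy]-3-[2,2-dimethyl-8-(3-methylbut-2-en-1-yl)-2H-chromen-6-yl]propanal | CC(C)=CCc1cc([C@H](Oc2cc(O[Si](C(C)C)(C(C)C)C(C)C)ccc2Br)CC=O)cc2c1OC(C)(C)C=C2 | intermediate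
19 | (3R)-3-[2-bromo-5-(triisopropylsilyloxy)phenoxy]-3-[2,2-dimethyl-8-(3-methylbut-2-en-1-yl)-2H-chromen-6-yl]propanoic acid | CC(C)=CCc1cc([C@H](Oc2cc(O[Si](C(C)C)(C(C)C)C(C)C)ccc2Br)CC(=O)O)cc2c1OC(C)(C)C=C2 | intermediate
20 | (3R)-3-[2-bromo-5-(triisopropylsilyloxy)phenoxy]-3-[2,2-dimethyl-8-(3-methylbut-2-en-1-yl)-2H-chromen-6-yl]-1-(1H-imidazol-1-yl)propan-1-one | CC(C)=CCc1cc([C@H](Oc2cc(O[Si](C(C)C)(C(C)C)C(C)C)ccc2Br)CC(=O)n2ccnc2)cc2c1OC(C)(C)C=C2 | intermediate
21 | (3R)-3-[2-bromo-5-(triisopropylsilyloxy)phenoxy]-3-[2,2-dimethyl-8-(3-methylbut-2-en-1-yl)-2H-chromen-6-yl]-N-methoxy-N-methylpropanamide | CC(C)=CCc1cc([C@H](Oc2cc(O[Si](C(C)C)(C(C)C)C(C)C)ccc2Br)CC(=O)N(C)OC)cc2c1OC(C)(C)C=C2 | intermediate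
22 | aryllithium from 21 (lithium in place of bromine at C4a) | CC(C)=CCc1cc([C@H](Oc2cc(O[Si](C(C)C)(C(C)C)C(C)C)ccc2[Li])CC(=O)N(C)OC)cc2c1OC(C)(C)C=C2 | intermediate
23 | lithium (2R)-2-[2,2-dimethyl-8-(3-methylbut-2-en-1-yl)-2H-chromen-6-yl]-4-[methoxy(methyl)amino]-7-[(triisopropylsilyl)oxy]chroman-4-olate (tetrahedral adduct, C4 epimers) | CC(C)=CCc1cc([C@H]2CC(O[Li])(N(C)OC)c3ccc(O[Si](C(C)C)(C(C)C)C(C)C)cc3O2)cc2c1OC(C)(C)C=C2 | intermediate
24 | (2R)-2-[2,2-dimethyl-8-(3-methylbut-2-en-1-yl)-2H-chromen-6-yl]-7-[(triisopropylsilyl)oxy]chroman-4-one | CC(C)=CCc1cc([C@H]2CC(=O)c3ccc(O[Si](C(C)C)(C(C)C)C(C)C)cc3O2)cc2c1OC(C)(C)C=C2 | intermediate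
25 | ent-abyssinone III, (2R)-7-hydroxy-2-[2,2-dimethyl-8-(3-methylbut-2-en-1-yl)-2H-chromen-6-yl]chroman-4-one | CC(C)=CCc1cc([C@H]2CC(=O)c3ccc(O)cc3O2)cc2c1OC(C)(C)C=C2 | target

**Step count and risks**

Total step count: 13. Longest linear sequence: 12 steps (steps 1–6 and 8–13; step 7 is the one-step side branch to ring A).

Steps most likely to fail:

1. Step 12. After the bromine–lithium exchange, proton transfer from C3 to the aryllithium (or direct deprotonation of C3 by t-BuLi) followed by β-elimination of the aryloxide would destroy the C2–O1 bond; anion translocation to the benzylic C2 is a second escape path. The fallback avoids organolithium chemistry and closes the ring reductively at the aldehyde oxidation level. It sets out from alcohol 17, which is oxidised with Dess–Martin periodinane (NaHCO3 buffer, CH2Cl2) to aldehyde 18, isolated in this variant. A nickel-catalysed reductive aryl bromide–aldehyde cyclisation of the Nozaki–Hiyama–Kishi type (NiBr2·dme, 2,2'-bipyridine ligand, Zn, DMA, rt) then joins C4a to C4 and gives (2R)-2-[2,2-dimethyl-8-(3-methylbut-2-en-1-yl)-2H-chromen-6-yl]-7-[(triisopropylsilyl)oxy]chroman-4-ol F1 as a mixture of C4 epimers. Dess–Martin oxidation of both epimers comes back to the route at ketone 24.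

2. Step 8. Reversible re-ionisation of the electron-rich branched ether by the iridium catalyst may erode the enantiomeric purity and lead to isomerisation to the linear ether, and the ortho-bromo aryloxide may attack slowly. The fallback is an enantioconvergent copper-catalysed propargylic etherification followed by semihydrogenation. It sets out from aldehyde 7, which is treated with HC≡CMgBr (THF, 0 °C) to give racemic 1-[2,2-dimethyl-8-(3-methylbut-2-en-1-yl)-2H-chromen-6-yl]prop-2-yn-1-ol F2. Acetylation (Ac2O, Et3N, DMAP) gives the racemic propargylic acetate F3. Reaction of F3 with phenol 13 under (CuOTf)2·C6H6, a chiral pybox ligand and i-Pr2NEt, through a copper allenylidene and with the ligand enantiomer chosen for the (R) sense, gives the (R)-aryl propargyl ether F4. Semihydrogenation of the terminal alkyne (H2, Pd/CaCO3 poisoned with Pb(OAc)2, quinoline) comes back to the route at allyl ether 15.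

3. Step 3. Transmetalation through the γ-carbon of the allylic stannane would give the 1,1-dimethylallyl regioisomer, and the prenyl double bond may migrate into conjugation at 90 °C. The fallback replaces the palladium coupling by an arylcopper allylation. It sets out from bromide 5, whose aldehyde is protected with ethylene glycol (PPTS, benzene, water removal) as 2-(8-bromo-2,2-dimethyl-2H-chromen-6-yl)-1,3-dioxolane F5. Bromine–lithium exchange (n-BuLi, THF, −78 °C), transmetalation with CuBr·SMe2 and SN2 alkylation with prenyl bromide give 2-[2,2-dimethyl-8-(3-methylbut-2-en-1-yl)-2H-chromen-6-yl]-1,3-dioxolane F6. Mild hydrolysis (PPTS, wet acetone) comes back to the route at aldehyde 7.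

**Further compounds**

F1 | step 12 | (2R)-2-[2,2-dimethyl-8-(3-methylbut-2-en-1-yl)-2H-chromen-6-yl]-7-[(triisopropylsilyl)oxy]chroman-4-ol (C4 epimers) | CC(C)=CCc1cc([C@H]2CC(O)c3ccc(O[Si](C(C)C)(C(C)C)C(C)C)cc3O2)cc2c1OC(C)(C)C=C2
F2 | step 8 | racemic 1-[2,2-dimethyl-8-(3-methylbut-2-en-1-yl)-2H-chromen-6-yl]prop-2-yn-1-ol | C#CC(O)c1cc(CC=C(C)C)c2OC(C)(C)C=Cc2c1
F3 | step 8 | racemic 1-[2,2-dimethyl-8-(3-methylbut-2-en-1-yl)-2H-chromen-6-yl]prop-2-yn-1-yl acetate | CC(=O)OC(C#C)c1cc(CC=C(C)C)c2OC(C)(C)C=Cc2c1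
F4 | step 8 | {4-bromo-3-[(1R)-1-[2,2-dimethyl-8-(3-methylbut-2-en-1-yl)-2H-chromen-6-yl]prop-2-yn-1-yloxy]phenoxy}triisopropylsilane | CC(C)=CCc1cc([C@H](Oc2cc(O[Si](C(C)C)(C(C)C)C(C)C)ccc2Br)C#C)cc2c1OC(C)(C)C=C2
F5 | step 3 | 2-(8-bromo-2,2-dimethyl-2H-chromen-6-yl)-1,3-dioxolane | Brc1cc(C2OCCO2)cc2C=CC(C)(C)Oc12
F6 | step 3 | 2-[2,2-dimethyl-8-(3-methylbut-2-en-1-yl)-2H-chromen-6-yl]-1,3-dioxolane | CC(C)=CCc1cc(C2OCCO2)cc2C=CC(C)(C)Oc12
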